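The decalin is cut at C9–C10 and, inside ring A, at C4–C5. Ring A (C1–C5, C10) is carried as a 1,2,2-trimethylcyclopentane whose quaternary carbon, the future C10, bears the C5 carbinol; the C5 oxygen is tied to C8 as a 2-alkylidene-tetrahydrofuran, a temporary ring. Lewis-acid ionisation of C5–O lets the neighbouring quaternary carbon C4 shift to C5, enlarging the cyclopentane to ring A; the resulting C10 cation is captured at C9 by the released enolate, which closes ring B as its C8 ketone. One catalyst-set stereocentre (C5) thereby fixes C10 and C9. The step exploits the contiguous C4(gem-dimethyl)–C5(H)–C10(quaternary) array of ring A.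

Key step: step 9

Remark: atoms carry labdane numbers (C1–C10 decalin, C11–C15 side chain, C16 the C13 methyl, C17 the carboxyl carbon, C20 the C10 methyl). The target is (5S,9R,10S). The quaternary ring carbon of 8, 9 and 12 is racemic, and 13 and 14 are pairs of epimers at that carbon; it becomes the planar C10 cation in step 9, so both epimers converge.

Step 1
Reactants: 1 geranyl acetate
Product: 2 (2E)-3-methyl-6-oxohex-2-en-1-yl acetate
Conditions: O3 (1.0 equiv), CH2Cl2/pyridine, −78 °C; then Me2S, −78 °C → rt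
Reagents that add atoms: ozone, [O-][O+]=O
Why: Chemoselective ozonolysis (Criegee mechanism) of the electron-rich distal trisubstituted alkene, the 2,3-alkene being deactivated by the allylic acetate and keeping its E geometry.

Step 2
Reactants: 2 (2E)-3-methyl-6-oxohex-2-en-1-yl acetate
Product: 4 (2E)-3-methylhept-2-en-6-yn-1-ol, via hydroxy aldehyde 3 (not isolated)
Conditions: K2CO3 (2 equiv), MeOH, 0 °C → rt; then dimethyl (1-diazo-2-oxopropyl)phosphonate (1.2 equiv), rt
Reagents that add atoms: dimethyl (1-diazo-2-oxopropyl)phosphonate, CC(=O)C(=[N+]=[N-])P(=O)(OC)OC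
Why: Acetate methanolysis followed by Seyferth–Gilbert homologation with the Ohira–Bestmann reagent turns the aldehyde carbon (C9) into the internal carbon of a terminal alkyne and adds C8, with no stereocentre formed.

Step 3
Reactants: 4 (2E)-3-methylhept-2-en-6-yn-1-ol
Product: 5 tert-butyl(dimethyl){[(2E)-3-methylhept-2-en-6-yn-1-yl]oxy}silane
Conditions: TBSCl, imidazole, DMF, 0 °C → rt
Reagents that add atoms: tert-butyldimethylsilyl chloride, CC(C)(C)[Si](C)(C)Cl
Why: Standard silylation of the primary allylic alcohol protects C15–O through the organometallic, Lewis-acid and palladium steps.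

Step 4
Reactants: 6 1-(2-methylcyclopent-1-en-1-yl)ethan-1-one
Product: 8 rac-1-(1,2,2-trimethylcyclopentyl)ethan-1-one, via lithium enolate 7 (not isolated)
Conditions: Me2CuLi (1.5 equiv), Et2O, −20 → 0 °C; then MeI (5 equiv), DMPU, THF, 0 °C → rt
Reagents that add atoms: lithium dimethylcuprate, [Li+].C[Cu-]C; iodomethane, CI
Why: Organocuprate 1,4-addition to the β,β-disubstituted enone gives the regiodefined tetrasubstituted enolate 7, whose C-methylation (conjugate addition–enolate alkylation) builds the two adjacent quaternary carbons, the new stereocentre being racemic by design.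

Step 5
Reactants: 8 rac-1-(1,2,2-trimethylcyclopentyl)ethan-1-one
Product: 9 rac-1-(1,2,2-trimethylcyclopentyl)prop-2-en-1-one
Conditions: (CH2O)n, N-methylanilinium trifluoroacetate, THF, reflux
Reagents that add atoms: paraformaldehyde (as formaldehyde), C=O
Why: Mannich-type α-methylenation at the only enolisable position, the methyl group, followed by amine elimination gives the tert-alkyl vinyl ketone.

Step 6
Reactants: 5 tert-butyl(dimethyl){[(2E)-3-methylhept-2-en-6-yn-1-yl]oxy}silane; 9 rac-1-(1,2,2-trimethylcyclopentyl)prop-2-en-1-one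
Product: 12 rac-(8E)-10-{[tert-butyl(dimethyl)silyl]oxy}-8-methyl-1-(1,2,2-trimethylcyclopentyl)dec-8-en-4-yn-1-one, via lithium acetylide 10 (not isolated), via diethylalkynylalane 11 (not isolated)
Conditions: 5, n-BuLi, Et2O, −78 → 0 °C; Et2AlCl (1.0 equiv), 0 °C; then 9, Et2O/hexane, −15 °C → rt; aq. NH4Cl
Reagents that add atoms: none
Why: Conjugate alkynylation with an alkynyl(diethyl)alane, which transfers the alkynyl group 1,4 through a six-membered transition state to the s-cis tert-alkyl vinyl ketone and so joins C7 to C8.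

Step 7
Reactants: 12 rac-(8E)-10-{[tert-butyl(dimethyl)silyl]oxy}-8-methyl-1-(1,2,2-trimethylcyclopentyl)dec-8-en-4-yn-1-one
Product: 13 (1S,8E)-10-{[tert-butyl(dimethyl)silyl]oxy}-8-methyl-1-(1,2,2-trimethylcyclopentyl)dec-8-en-4-yn-1-ol
Conditions: (R)-2-methyl-CBS-oxazaborolidine (20 mol %), catecholborane (1.5 equiv), toluene, −78 → −40 °C; MeOH, then aq. NaOH
Reagents that add atoms: none
Why: Corey–Bakshi–Shibata reduction, in which the (R)-oxazaborolidine distinguishes the bulky tert-alkyl group from the primary chain and sets the (S)-carbinol at C5 under catalyst control, while catecholborane spares alkyne and alkene.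

Step 8
Reactants: 13 (1S,8E)-10-{[tert-butyl(dimethyl)silyl]oxy}-8-methyl-1-(1,2,2-trimethylcyclopentyl)dec-8-en-4-yn-1-ol
Product: 14 (2Z,5S)-2-[(4E)-6-{[tert-butyl(dimethyl)silyl]oxy}-4-methylhex-4-en-1-ylidene]-5-(1,2,2-trimethylcyclopentyl)oxolane
Conditions: Ph3PAuCl (2 mol %), AgOTf (2 mol %), toluene, rt; filtration through basic Al2O3
Reagents that add atoms: none
Why: Alkynol cycloisomerisation (5-exo-dig hydroalkoxylation) by π-activation of the alkyne with cationic monovalent gold, anti-oxyauration and protodeauration giving the Z enol ether that ties O–C5 to C8 without touching C5.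

Step 9
Reactants: 14 (2Z,5S)-2-[(4E)-6-{[tert-butyl(dimethyl)silyl]oxy}-4-methylhex-4-en-1-ylidene]-5-(1,2,2-trimethylcyclopentyl)oxolane
Product: 16 (1R,4aS,8aS)-1-[(3E)-5-{[tert-butyl(dimethyl)silyl]oxy}-3-methylpent-3-en-1-yl]-5,5,8a-trimethyloctahydronaphthalen-2(1H)-one, via cyclohexyl cation aluminium enolate zwitterion 15 (not isolated)
Conditions: Me2AlCl (2.5 equiv), CH2Cl2, −78 → 0 °C; aq. NaHCO3
Reagents that add atoms: none
Why: Proposed new method: Me2AlCl binds the enol-ether oxygen of 14 and turns it into an aluminium-enolate leaving group; because C5 is a neopentyl-type secondary carbon, C5–O heterolysis is expected only in concert with the anti-periplanar 1,2-shift of the ring bond C10–C4 (Wagner–Meerwein ring expansion), which enlarges the cyclopentane to the six-membered ring A, inverts C5 and leaves the tertiary C10 cation tethered to the Z aluminium enolate (zwitterion 15). The enolate carbon C9 then captures C10 through a chair transition state, closing ring B in a 6-endo mode with respect to the enolate C8=C9 bond (6-enolendo) and delivering the C8 ketone. The closest known reaction types are the Petasis–Ferrier and related Lewis-acid [1,3] O-to-C rearrangements of cyclic enol ethers, so far triggered at oxocarbenium, allylic, benzylic or tertiary ether carbons, and the solvolytic cyclopentylcarbinyl-to-cyclohexyl ring expansion; new is that σ-participation of the strained ring bond replaces a cation-stabilising substituent. C5 is set by stereospecific inversion of the CBS-derived carbinol, C10 by attack of C9 anti to the just-migrated C4–C5 bond with the C5 tether equatorial (trans ring fusion, axial C10 methyl), and C9 by the Z enolate geometry, which places the side chain equatorial, the position also favoured by equilibration next to the ketone. The step needs migration of the quaternary C4 rather than C1H2 or the methyl group, which the higher migratory aptitude of the fully substituted carbon and the relief of ring strain and of the vicinal quaternary congestion should secure, and C- rather than O-recombination, which is self-correcting because an O-bound tertiary enol ether would re-ionise to the same ion pair. Both epimers of 14 at the cyclopentane quaternary carbon converge, since that carbon becomes the planar C10 cation.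

Step 10
Reactants: 16 (1R,4aS,8aS)-1-[(3E)-5-{[tert-butyl(dimethyl)silyl]oxy}-3-methylpent-3-en-1-yl]-5,5,8a-trimethyloctahydronaphthalen-2(1H)-one
Product: 17 (1R,4aS,8aS)-1-[(3E)-5-{[tert-butyl(dimethyl)silyl]oxy}-3-methylpent-3-en-1-yl]-5,5,8a-trimethyl-1,4,4a,5,6,7,8,8a-octahydronaphthalen-2-yl trifluoromethanesulfonate
Conditions: KN(SiMe3)2 (1.1 equiv), THF, −78 °C; then PhNTf2, −78 → 0 °C
Reagents that add atoms: N-phenylbis(trifluoromethanesulfonimide), O=S(=O)(N(c1ccccc1)S(=O)(=O)C(F)(F)F)C(F)(F)F
Why: Kinetic deprotonation at the unhindered C7 methylene (C9 is tertiary and shielded by the quaternary C10) and O-triflation of the enolate fix the C7=C8 double bond as the enol triflate.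

Step 11
Reactants: 17 (1R,4aS,8aS)-1-[(3E)-5-{[tert-butyl(dimethyl)silyl]oxy}-3-methylpent-3-en-1-yl]-5,5,8a-trimethyl-1,4,4a,5,6,7,8,8a-octahydronaphthalen-2-yl trifluoromethanesulfonate
Product: 18 (1R,4aS,8aS)-1-[(3E)-5-{[tert-butyl(dimethyl)silyl]oxy}-3-methylpent-3-en-1-yl]-5,5,8a-trimethyl-1,4,4a,5,6,7,8,8a-octahydronaphthalene-2-carboxylic acid
Conditions: Pd(OAc)2 (5 mol %), dppf (10 mol %), CO (1 atm), KOAc (4 equiv), DMF/H2O, 50 °C
Reagents that add atoms: carbon monoxide, [C-]#[O+]; water, O
Why: Palladium-catalysed hydroxycarbonylation of the enol triflate (oxidative addition to zerovalent palladium formed in situ, CO insertion, capture of the acyl-palladium by acetate and water) attaches C17 to C8 as the conjugated acid, while the allylic silyl ether is inert.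

Step 12
Reactants: 18 (1R,4aS,8aS)-1-[(3E)-5-{[tert-butyl(dimethyl)silyl]oxy}-3-methylpent-3-en-1-yl]-5,5,8a-trimethyl-1,4,4a,5,6,7,8,8a-octahydronaphthalene-2-carboxylic acid
Product: 19 (1R,4aS,8aS)-1-[(3E)-5-hydroxy-3-methylpent-3-en-1-yl]-5,5,8a-trimethyl-1,4,4a,5,6,7,8,8a-octahydronaphthalene-2-carboxylic acid
Conditions: HF·pyridine, THF/pyridine, 0 °C → rt
Reagents that add atoms: none
Why: Fluoride-mediated desilylation of the primary allylic silyl ether, to which the conjugated acid and both alkenes are inert.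

Step 13
Reactants: 19 (1R,4aS,8aS)-1-[(3E)-5-hydroxy-3-methylpent-3-en-1-yl]-5,5,8a-trimethyl-1,4,4a,5,6,7,8,8a-octahydronaphthalene-2-carboxylic acid
Product: 20 (1R,4aS,8aS)-1-[(3E)-5-acetoxy-3-methylpent-3-en-1-yl]-5,5,8a-trimethyl-1,4,4a,5,6,7,8,8a-octahydronaphthalene-2-carboxylic acid
Conditions: Ac2O, pyridine, DMAP (cat.), CH2Cl2, 0 °C → rt; then aq. NaHCO3/THF
Reagents that add atoms: acetic anhydride, CC(=O)OC(C)=O
Why: DMAP-catalysed acetylation of the primary allylic alcohol, the mixed anhydride formed at the carboxylic acid being hydrolysed in the aqueous bicarbonate work-up.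

Compound list

1 | geranyl acetate, (2E)-3,7-dimethylocta-2,6-dien-1-yl acetate | CC(C)=CCC/C(C)=C/COC(C)=O | starting material
2 | (2E)-3-methyl-6-oxohex-2-en-1-yl acetate | O=CCC/C(C)=C/COC(C)=O | intermediate
3 | (4E)-6-hydroxy-4-methylhex-4-enal | O=CCC/C(C)=C/CO | intermediate (not isolated)
4 | (2E)-3-methylhept-2-en-6-yn-1-ol | C#CCC/C(C)=C/CO | intermediate
5 | tert-butyl(dimethyl){[(2E)-3-methylhept-2-en-6-yn-1-yl]oxy}silane | C#CCC/C(C)=C/CO[Si](C)(C)C(C)(C)C | intermediate
6 | 1-(2-methylcyclopent-1-en-1-yl)ethan-1-one (1-acetyl-2-methylcyclopentene) | CC(=O)C1=C(C)CCC1 | starting material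
7 | lithium 1-(2,2-dimethylcyclopentylidene)ethan-1-olate | [Li+].[O-]C(C)=C1CCCC1(C)C | intermediate (not isolated)
8 | rac-1-(1,2,2-trimethylcyclopentyl)ethan-1-one | CC(=O)C1(C)CCCC1(C)C | intermediate
9 | rac-1-(1,2,2-trimethylcyclopentyl)prop-2-en-1-one | C=CC(=O)C1(C)CCCC1(C)C | intermediate
10 | lithium acetylide of 5, [(6E)-8-{[tert-butyl(dimethyl)silyl]oxy}-6-methyloct-6-en-2-yn... no: (5E)-7-{[tert-butyl(dimethyl)silyl]oxy}-5-methylhept-5-en-1-yn-1-yl]lithium | [Li]C#CCC/C(C)=C/CO[Si](C)(C)C(C)(C)C | intermediate (not isolated)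
11 | [(5E)-7-{[tert-butyl(dimethyl)silyl]oxy}-5-methylhept-5-en-1-yn-1-yl](diethyl)alumane | CC[Al](CC)C#CCC/C(C)=C/CO[Si](C)(C)C(C)(C)C | intermediate (not isolated)
12 | rac-(8E)-10-{[tert-butyl(dimethyl)silyl]oxy}-8-methyl-1-(1,2,2-trimethylcyclopentyl)dec-8-en-4-yn-1-one | CC(C)(C)[Si](C)(C)OC/C=C(\C)CCC#CCCC(=O)C1(C)CCCC1(C)C | intermediate
13 | (1S,8E)-10-{[tert-butyl(dimethyl)silyl]oxy}-8-methyl-1-(1,2,2-trimethylcyclopentyl)dec-8-en-4-yn-1-ol (both epimers at the ring quaternary carbon) | CC(C)(C)[Si](C)(C)OC/C=C(\C)CCC#CCC[C@H](O)C1(C)CCCC1(C)C | intermediate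
14 | (2Z,5S)-2-[(4E)-6-{[tert-butyl(dimethyl)silyl]oxy}-4-methylhex-4-en-1-ylidene]-5-(1,2,2-trimethylcyclopentyl)oxolane (both epimers at the ring quaternary carbon) | CC(C)(C)[Si](C)(C)OC/C=C(\C)CC/C=C1\O[C@H](C2(C)CCCC2(C)C)CC1 | intermediate
15 | zwitterion: (6R)-1,5,5-trimethylcyclohexan-1-ylium (C10 cation of ring A) carrying at C5 the Z chloro(dimethyl)aluminate enolate chain | CC(C)(C)[Si](C)(C)OC/C=C(\C)CC/C=C(\O[Al-](C)(C)Cl)CC[C@H]1C(C)(C)CCC[C+]1C | intermediate (not isolated)
16 | (1R,4aS,8aS)-1-[(3E)-5-{[tert-butyl(dimethyl)silyl]oxy}-3-methylpent-3-en-1-yl]-5,5,8a-trimethyloctahydronaphthalen-2(1H)-one | CC(C)(C)[Si](C)(C)OC/C=C(\C)CC[C@H]1C(=O)CC[C@H]2C(C)(C)CCC[C@]12C | intermediate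
17 | (1R,4aS,8aS)-1-[(3E)-5-{[tert-butyl(dimethyl)silyl]oxy}-3-methylpent-3-en-1-yl]-5,5,8a-trimethyl-1,4,4a,5,6,7,8,8a-octahydronaphthalen-2-yl trifluoromethanesulfonate | CC(C)(C)[Si](C)(C)OC/C=C(\C)CC[C@H]1C(OS(=O)(=O)C(F)(F)F)=CC[C@H]2C(C)(C)CCC[C@]12C | intermediate
18 | (1R,4aS,8aS)-1-[(3E)-5-{[tert-butyl(dimethyl)silyl]oxy}-3-methylpent-3-en-1-yl]-5,5,8a-trimethyl-1,4,4a,5,6,7,8,8a-octahydronaphthalene-2-carboxylic acid | CC(C)(C)[Si](C)(C)OC/C=C(\C)CC[C@H]1C(C(=O)O)=CC[C@H]2C(C)(C)CCC[C@]12C | intermediate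
19 | (1R,4aS,8aS)-1-[(3E)-5-hydroxy-3-methylpent-3-en-1-yl]-5,5,8a-trimethyl-1,4,4a,5,6,7,8,8a-octahydronaphthalene-2-carboxylic acid | OC/C=C(\C)CC[C@H]1C(C(=O)O)=CC[C@H]2C(C)(C)CCC[C@]12C | intermediate
20 | (1R,4aS,8aS)-1-[(3E)-5-acetoxy-3-methylpent-3-en-1-yl]-5,5,8a-trimethyl-1,4,4a,5,6,7,8,8a-octahydronaphthalene-2-carboxylic acid (15-acetoxylabda-7,13E-dien-17-oic acid) | CC(=O)OC/C=C(\C)CC[C@H]1C(C(=O)O)=CC[C@H]2C(C)(C)CCC[C@]12C | target

In the line for 10 the name to use is the second one given: [(5E)-7-{[tert-butyl(dimethyl)silyl]oxy}-5-methylhept-5-en-1-yn-1-yl]lithium.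

Total step count: 13. Longest linear sequence: 11 steps (1–3, then 6–13, from geranyl acetate); the cyclopentane branch is steps 4 and 5.

Steps most likely to fail

1. Step 9 (Proposed new method). Ionisation of C5–O may not couple cleanly to the C4 shift. The enol ether may instead be hydrolysed or isomerised by the Lewis acid, the wrong ring bond may migrate, or the C10 cation may lose a proton or suffer a hydride shift from C5 before C9 attacks, which would erase the C5 information. Methyl or chloride transfer from aluminium to C10 is a further drain. Fallback with known chemistry, from 13 back to 16, separating ring expansion from ring B closure: 13 would be mesylated (MsCl, Et3N, CH2Cl2, 0 °C) to (1S,8E)-10-{[tert-butyl(dimethyl)silyl]oxy}-8-methyl-1-(1,2,2-trimethylcyclopentyl)dec-8-en-4-yn-1-yl methanesulfonate F1. Buffered solvolysis (acetone/H2O, CaCO3, 50 °C), the classical Wagner–Meerwein ring expansion of a cyclopentylcarbinyl sulfonate, should then give with inversion at C5 the tertiary alcohol (2S)-2-[(7E)-9-{[tert-butyl(dimethyl)silyl]oxy}-7-methylnon-7-en-3-yn-1-yl]-1,3,3-trimethylcyclohexan-1-ol F2. Gold-catalysed 6-exo-dig hydroalkoxylation (Ph3PAuCl, AgOTf, toluene) would give the bicyclic enol ether (2Z,4aS)-2-[(4E)-6-{[tert-butyl(dimethyl)silyl]oxy}-4-methylhex-4-en-1-ylidene]-5,5,8a-trimethyloctahydro-2H-chromene F3. Its tertiary C10–O bond is of the kind known to ionise in Petasis–Ferrier-type O-to-C rearrangements (Me2AlCl, CH2Cl2, −78 → 0 °C), and recombination at C9 returns to ketone 16.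

2. Step 4. C-Methylation of the hindered tetrasubstituted enolate next to a quaternary carbon may be slower than proton exchange, so the enolate can equilibrate to the methyl side and be alkylated there or twice. Fallback from 6 back to 8, installing the methyl group by cyclopropanation instead of enolate alkylation: copper-catalysed 1,4-addition with in situ silylation (MeMgBr, CuI cat., Me3SiCl, THF, −40 °C) would give trimethyl{[1-(2,2-dimethylcyclopentylidene)ethyl]oxy}silane F4. Simmons–Smith cyclopropanation (Et2Zn, CH2I2, CH2Cl2, 0 °C) would give trimethyl[(1,4,4-trimethylspiro[2.4]heptan-1-yl)oxy]silane F5. Basic methanolysis (K2CO3, MeOH) then desilylates and opens the cyclopropanol at its CH2–C(O) bond, which leaves the new methyl group on the ring carbon and arrives at 8.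

3. Step 6. The alkynylalane may add 1,2 to the carbonyl, or the vinyl ketone may polymerise or be consumed by enolate-type side reactions before 1,4-transfer. Fallback from 5 and 8 back to 12, making the C6–C7 bond by enolate alkylation instead of the C7–C8 bond by conjugate addition: 5 would be hydroxymethylated (n-BuLi, THF, −78 °C; (CH2O)n) to (6E)-8-{[tert-butyl(dimethyl)silyl]oxy}-6-methyloct-6-en-2-yn-1-ol F6 and converted (CBr4, PPh3, CH2Cl2, Appel reaction) into {[(2E)-8-bromo-3-methyloct-2-en-6-yn-1-yl]oxy}(tert-butyl)dimethylsilane F7. Ketone 8, enolisable only at its methyl group, would be deprotonated (LiN(iPr)2, THF, −78 °C) to lithium 1-(1,2,2-trimethylcyclopentyl)ethen-1-olate F8 and alkylated with F7 to give 12.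

Further compounds

F1 | step 9 | (1S,8E)-10-{[tert-butyl(dimethyl)silyl]oxy}-8-methyl-1-(1,2,2-trimethylcyclopentyl)dec-8-en-4-yn-1-yl methanesulfonate | CC(C)(C)[Si](C)(C)OC/C=C(\C)CCC#CCC[C@H](OS(C)(=O)=O)C1(C)CCCC1(C)C
F2 | step 9 | (2S)-2-[(7E)-9-{[tert-butyl(dimethyl)silyl]oxy}-7-methylnon-7-en-3-yn-1-yl]-1,3,3-trimethylcyclohexan-1-ol | CC(C)(C)[Si](C)(C)OC/C=C(\C)CCC#CCC[C@H]1C(C)(C)CCCC1(C)O
F3 | step 9 | (2Z,4aS)-2-[(4E)-6-{[tert-butyl(dimethyl)silyl]oxy}-4-methylhex-4-en-1-ylidene]-5,5,8a-trimethyloctahydro-2H-chromene | CC(C)(C)[Si](C)(C)OC/C=C(\C)CC/C=C1\OC2(C)CCCC(C)(C)[C@@H]2CC1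
F4 | step 4 | trimethyl{[1-(2,2-dimethylcyclopentylidene)ethyl]oxy}silane | C[Si](C)(C)OC(C)=C1CCCC1(C)C
F5 | step 4 | trimethyl[(1,4,4-trimethylspiro[2.4]heptan-1-yl)oxy]silane | CC1(O[Si](C)(C)C)CC12CCCC2(C)C
F6 | step 6 | (6E)-8-{[tert-butyl(dimethyl)silyl]oxy}-6-methyloct-6-en-2-yn-1-ol | OCC#CCC/C(C)=C/CO[Si](C)(C)C(C)(C)C
F7 | step 6 | {[(2E)-8-bromo-3-methyloct-2-en-6-yn-1-yl]oxy}(tert-butyl)dimethylsilane | BrCC#CCC/C(C)=C/CO[Si](C)(C)C(C)(C)C
F8 | step 6 | lithium 1-(1,2,2-trimethylcyclopentyl)ethen-1-olate | [Li+].[O-]C(=C)C1(C)CCCC1(C)C
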